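The route rests on disconnecting C3–C4 in the seven-membered ring (C1–C2–C3–C4–C5–C6–C11): the free C3 carbinol adjoins the gem-dimethyl carbon C4, which hangs on cyclobutane carbon C5, 1,3-cis to the C1 arm on C11. In the forward sense an iron hydride (from Fe(acac)3 and PhSiH3) hands a hydrogen atom to an isopropenyl group on C5 and the tertiary C4 radical adds to a C3 aldehyde, so one operation forges C3–C4, the second C4 methyl, the cycloheptane and the C3 stereocentre. The precursor is a bicyclo[3.1.1]heptenone (cyclobutane C5, C6, C10, C11 bridged by the C7–C9 enone) carrying C5–H isopropenyl and a C1-angeloyloxy, C2-isovaleryloxy C3-aldehyde chain; its cyclisation gives the target directly.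

Key step: step 21

Numbering used throughout: C1 angelate carbinol, C2 isovalerate carbinol, C3 free carbinol, C4 CMe2, cyclobutane C5 (next to C4), C6 (next to the ketone), C10 (next to C9) and C11 (quaternary, CH3, next to C1), enone bridge C7(=O)–C8=C9(CH3) from C6 to C10; "syn" and "anti" refer to this bridge, and CIP descriptors refer to this numbering.

Remark on the chemistry: C5 is carried as C–H and never as a tertiary cyclobutanol, because a hydroxyl there would sit β to the C7 ketone in a strained ring (retro-aldol) and would need a late deoxygenation; the carbon skeleton, the alkene and the aldehyde of the key step are unchanged.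

Remark on the chemistry: the angelate is put on before the key step, so that the cyclisation product is the target and no hydroxyl has to be told apart afterwards.

Remark on the chemistry: the series is racemic up to step 11 (SMILES show the enantiomer that is carried on) and is resolved there by the chiral borane.

Remark on the chemistry: 12–23 are expected as pairs of geometric isomers about C4=C5, 19–32 as C3 epimers and 21–24 with an unassigned C7 carbinol; these elements are erased in steps 15, 20 and 16, so the SMILES leave them open.

Assumption: allyl 4-methoxybenzyl ether is taken as a catalogue reagent.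

Step 1
Reactants: 1 geranyl acetate
Product: 2 (2E,6E)-8-hydroxygeranyl acetate
Conditions: SeO2 (cat.), t-BuOOH, salicylic acid (cat.), CH2Cl2, rt
Reagents that add atoms: tert-butyl hydroperoxide, CC(C)(C)OO
Why: SeO2/t-BuOOH allylic oxidation (ene reaction then [2,3]-sigmatropic shift) attacks the electron-rich remote trisubstituted alkene at its (E)-methyl group and leaves the alkene that is deactivated by the allylic acetate.

Step 2
Reactants: 2 (2E,6E)-8-hydroxygeranyl acetate
Product: 3 8-(tert-butyldiphenylsilyloxy)geranyl acetate
Conditions: TBDPSCl, imidazole, CH2Cl2, rt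
Reagents that add atoms: tert-butyl(chloro)diphenylsilane, CC(C)(C)[Si](Cl)(c1ccccc1)c1ccccc1
Why: Standard silylation of the primary allylic alcohol, the TBDPS ether being chosen to survive acid chloride formation, base and the chromium oxidation.

Step 3
Reactants: 3 8-(tert-butyldiphenylsilyloxy)geranyl acetate
Product: 4 8-(tert-butyldiphenylsilyloxy)geraniol
Conditions: K2CO3 (cat.), MeOH, rt
Reagents that add atoms: none
Why: Base-catalysed transesterification (Zemplén-type methanolysis) removes the acetate without touching the silyl ether or either alkene geometry.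

Step 4
Reactants: 4 8-(tert-butyldiphenylsilyloxy)geraniol
Product: 6 8-(tert-butyldiphenylsilyloxy)geranic acid, via dienal 5 (not isolated)
Conditions: TEMPO (cat.), PhI(OAc)2, CH2Cl2, rt; then t-BuOH, 2-methyl-2-butene, aq NaClO2, NaH2PO4, 0 °C to rt
Reagents that add atoms: sodium chlorite, [Na+].[O-]Cl=O
Why: TEMPO/PhI(OAc)2 oxidation to the enal followed in the same flask by Pinnick oxidation (2-methyl-2-butene as hypochlorite scavenger) should give the (2E)-acid without isomerising the conjugated alkene.

Step 5
Reactants: 6 8-(tert-butyldiphenylsilyloxy)geranic acid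
Product: 9 racemic methylidene cyclobutanone (C5 ketone; C9=CH2; C11 with CH3 syn; CH2OTBDPS anti), via acid chloride 7 (not isolated), via vinylketene 8 (not isolated)
Conditions: (COCl)2, DMF (cat.), CH2Cl2, 0 °C to rt, evaporate; then slow addition to Et3N, toluene, reflux, high dilution
Reagents that add atoms: none
Why: Dehydrochlorination at the C3 methyl gives a vinylketene that undergoes the known intramolecular crossed [2+2] ketene–alkene cycloaddition (ketene carbonyl carbon to the less substituted alkene carbon), suprafacial on the alkene, so the E geometry places the silyloxymethyl group anti and the methyl syn to the three-carbon bridge and fixes the relative configuration of C6, C10 and C11 in racemic form.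

Step 6
Reactants: 9 racemic methylidene cyclobutanone
Product: 10 racemic cyclobutanone with ring alkene C8=C9(CH3)
Conditions: RuHCl(CO)(PPh3)3 (cat.), toluene, 80 °C
Reagents that add atoms: none
Why: Hydride addition–elimination alkene isomerisation with RuHCl(CO)(PPh3)3 moves the exocyclic 1,1-disubstituted alkene to the more stable trisubstituted ring position (the β-pinene to α-pinene relationship), and the bridgeheads block any further migration.

Step 7
Reactants: 10 racemic cyclobutanone with ring alkene, 11 triethyl 2-phosphonopropionate
Product: 12 racemic alkylidene ester (C5=C4(CH3)CO2Et)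
Conditions: NaH, DME, 0 °C to reflux
Reagents that add atoms: triethyl 2-phosphonopropionate, CCOC(=O)C(C)P(=O)(OCC)OCC
Why: Horner–Wadsworth–Emmons olefination of the strained, non-enolisable cyclobutanone brings in the three carbons that become C4 and its two methyl groups, and the E/Z geometry of the new tetrasubstituted alkene does not matter because step 15 erases it.

Step 8
Reactants: 12 racemic alkylidene ester
Product: 13 racemic enone ester (C7 ketone)
Conditions: CrO3, 3,5-dimethylpyrazole, CH2Cl2, −20 °C
Reagents that add atoms: chromium trioxide, O=[Cr](=O)=O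
Why: Allylic oxidation with the CrO3–3,5-dimethylpyrazole complex converts the ring allylic methylene C7 into the enone (the α-pinene to verbenone transformation), while the electron-poor tetrasubstituted enoate is inert and C5 is no longer a ketone that would make a cleavable 1,3-diketone.

Step 9
Reactants: 13 racemic enone ester
Product: 14 racemic primary alcohol (C1H2OH)
Conditions: TBAF, AcOH, THF, 0 °C to rt
Reagents that add atoms: none
Why: Fluoride desilylation, buffered with acetic acid so that no alkoxide can add to the C7 ketone.

Step 10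
Reactants: 14 racemic primary alcohol
Product: 15 racemic C1 aldehyde
Conditions: Dess–Martin periodinane, CH2Cl2, rt
Reagents that add atoms: none
Why: Dess–Martin oxidation of the neopentyl primary alcohol gives an aldehyde with no α-hydrogen, which can neither enolise nor epimerise.

Step 11
Reactants: 15 racemic C1 aldehyde, 16 allyl 4-methoxybenzyl ether
Product: 18 (1S,2S)-syn homoallylic alcohol (C1–OH; C2–OPMB; vinyl), via Z-allylborane 17 (not isolated)
Conditions: 16, s-BuLi, THF, −78 °C; (+)-Ipc2BOMe; BF3·OEt2; then 15, −78 °C; HOCH2CH2NH2, rt; chromatography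
Reagents that add atoms: allyl 4-methoxybenzyl ether, C=CCOCc1ccc(OC)cc1
Why: Brown (Z)-γ-alkoxyallylboration through a closed chair transition state, in which the Z-borane gives the syn C1-hydroxy/C2-alkoxy pair and the isopinocampheyl groups from (−)-α-pinene direct attack to the Re face of the aldehyde to set (1S,2S) under reagent control; the mirror-image aldehyde gives a diastereomeric syn adduct that is removed by chromatography, so the step also resolves the series.

Step 12
Reactants: 18 (1S,2S)-syn homoallylic alcohol
Product: 19 triol (C3H(OH)–CH2OH)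
Conditions: OsO4 (cat.), N-methylmorpholine N-oxide, acetone/H2O, rt
Reagents that add atoms: N-methylmorpholine N-oxide, C[N+]1([O-])CCOCC1; water, O
Why: Upjohn dihydroxylation with catalytic OsO4 should take only the monosubstituted vinyl group, since the enone and enoate alkenes are electron-poor and hindered and no isopropenyl group is present yet; the C3 configuration is irrelevant.

Step 13
Reactants: 19 triol
Product: 20 terminal acetonide
Conditions: 2,2-dimethoxypropane, PPTS (cat.), CH2Cl2, rt
Reagents that add atoms: 2,2-dimethoxypropane, COC(C)(C)OC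
Why: Acid-catalysed transacetalisation forms the five-membered acetonide of the terminal 1,2-diol in preference to a dioxane involving the hindered C1 hydroxyl, which masks the future C3 aldehyde.

Step 14
Reactants: 20 terminal acetonide
Product: 21 triol (C1–OH; C7–OH; C5=C4(CH3)CH2OH)
Conditions: i-Bu2AlH, CH2Cl2, −78 °C; aq potassium sodium tartrate
Reagents that add atoms: none
Why: i-Bu2AlH reduces the conjugated ester to the primary allylic alcohol and the C7 ketone (1,2-reduction) to the allylic alcohol, which removes every carbonyl group before the hydrazide chemistry of step 15.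

Step 15
Reactants: 21 triol
Product: 24 isopropenyl diol (C5–H; isopropenyl cis to the C11 side chain), via sulfonylhydrazine 22 (not isolated), via allylic diazene 23 (not isolated)
Conditions: PPh3, DEAD, 2-nitrobenzenesulfonylhydrazide, THF, −30 °C to rt
Reagents that add atoms: none
Why: Reductive 1,3-transposition by Mitsunobu displacement of the primary allylic alcohol with the sulfonylhydrazide (the hindered secondary hydroxyls at C1 and C7 should stay out), loss of sulfinic acid and retro-ene loss of N2 from the allylic diazene, which delivers hydrogen to C5 from the face turned to the enone bridge, away from the bulky C1 chain on C11, so that the isopropenyl group ends cis to that chain.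

Step 16
Reactants: 24 isopropenyl diol
Product: 25 isopropenyl enone alcohol (C7 ketone; C1–OH)
Conditions: MnO2, CH2Cl2, rt
Reagents that add atoms: none
Why: MnO2 oxidises only the allylic C7 alcohol back to the enone and leaves the non-allylic C1 hydroxyl.

Step 17
Reactants: 25 isopropenyl enone alcohol, 26 angelic acid
Product: 28 C1 angelate, via mixed anhydride 27 (not isolated)
Conditions: 26, 2,4,6-trichlorobenzoyl chloride, Et3N, toluene, rt; then 25, 80 °C
Reagents that add atoms: angelic acid, C/C=C(/C)C(=O)O
Why: Yamaguchi-type acylation with the preformed angelic 2,4,6-trichlorobenzoic mixed anhydride, run without a nucleophilic catalyst, should transfer the angeloyl group to the only free hydroxyl with retention of the Z geometry.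

Step 18
Reactants: 28 C1 angelate
Product: 29 C2 alcohol
Conditions: DDQ, CH2Cl2/pH 7 buffer, 0 °C
Reagents that add atoms: none
Why: Oxidative cleavage of the 4-methoxybenzyl ether by DDQ (hydride abstraction, then hydrolysis of the oxocarbenium ion) frees the C2 hydroxyl under buffered conditions that spare the acetonide, the angelate and the alkenes.

Step 19
Reactants: 29 C2 alcohol, 30 isovaleryl chloride
Product: 31 C2 isovalerate
Conditions: pyridine, DMAP (cat.), CH2Cl2, 0 °C
Reagents that add atoms: isovaleryl chloride, CC(C)CC(=O)Cl
Why: Pyridine/DMAP acylation of the secondary C2 alcohol with the acid chloride, fast enough at 0 °C to forestall migration of the angelate from O1 to O2.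

Step 20
Reactants: 31 C2 isovalerate
Product: 33 C3 aldehyde (key-step precursor), via diol 32 (not isolated)
Conditions: H5IO6, EtOAc, rt
Reagents that add atoms: none
Why: Periodic acid hydrolyses the terminal acetonide and cleaves the liberated 1,2-diol in one operation (glycol cleavage), so the C3 aldehyde is released without any alkene oxidant and the isopropenyl group, the enone and the angelate stay untouched.

Step 21
Reactants: 33 C3 aldehyde (key-step precursor)
Product: 34 target CNP0251293.1
Conditions: Fe(acac)3 (30 mol %), PhSiH3, EtOH/HOCH2CH2OH, 40 °C, high dilution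
Reagents that add atoms: none
Why: An iron hydride generated from Fe(acac)3 and PhSiH3 gives a hydrogen atom to the CH2 terminus of the isopropenyl group (Markovnikov HAT); the tertiary C4 radical adds to the C3 carbonyl carbon, and the C3 alkoxy radical is reduced by divalent iron and protonated by ethanol, which returns the iron catalyst. The closest known reaction type is the iron-hydride HAT-initiated reductive radical cyclisation of alkenyl ketones and aldehydes to cycloalkanols, here extended from five- and six-membered to a seven-membered closure. The ring C1–C2–C3–C4–C5–C6–C11 closes in the 7-exo-trig mode on the C=O bond, templated by the cis-1,3 relation of the two arms on the cyclobutane, which holds C1 and C4 about 3 Å apart. The new C3 stereocentre is controlled by C2: the aldehyde should react in the polar Felkin–Anh rotamer with the C2–O bond anti to the forming C3–C4 bond, which puts the C3 hydroxyl cis to the C2 isovalerate. The step needs HAT to choose the 1,1-disubstituted alkene over the two conjugated trisubstituted alkenes (C8=C9 enone and angelate), which their substitution and electron poverty should secure. It also needs ring closure to outrun β-scission of the cyclobutane bonds C5–C6 and C5–C10 by the cyclobutylcarbinyl C4 radical; the enforced proximity helps, as does the fact that the rotamer aiming the radical orbital at C3 aligns it with C5–H and not with a ring bond.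

Compound list

1 | geranyl acetate | CC(C)=CCC/C(C)=C/COC(C)=O | starting material
2 | (2E,6E)-8-hydroxy-3,7-dimethylocta-2,6-dien-1-yl acetate | OC/C(C)=C/CC/C(C)=C/COC(C)=O | intermediate
3 | (2E,6E)-8-(tert-butyldiphenylsilyloxy)-3,7-dimethylocta-2,6-dien-1-yl acetate | CC(C)(C)[Si](c1ccccc1)(c1ccccc1)OC/C(C)=C/CC/C(C)=C/COC(C)=O | intermediate
4 | (2E,6E)-8-(tert-butyldiphenylsilyloxy)-3,7-dimethylocta-2,6-dien-1-ol | CC(C)(C)[Si](c1ccccc1)(c1ccccc1)OC/C(C)=C/CC/C(C)=C/CO | intermediate
5 | (2E,6E)-8-(tert-butyldiphenylsilyloxy)-3,7-dimethylocta-2,6-dienal (not isolated) | CC(C)(C)[Si](c1ccccc1)(c1ccccc1)OC/C(C)=C/CC/C(C)=C/C=O | intermediate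
6 | (2E,6E)-8-(tert-butyldiphenylsilyloxy)-3,7-dimethylocta-2,6-dienoic acid | CC(C)(C)[Si](c1ccccc1)(c1ccccc1)OC/C(C)=C/CC/C(C)=C/C(=O)O | intermediate
7 | acid chloride of 6 (not isolated) | CC(C)(C)[Si](c1ccccc1)(c1ccccc1)OC/C(C)=C/CC/C(C)=C/C(=O)Cl | intermediate
8 | vinylketene, (6E)-8-(tert-butyldiphenylsilyloxy)-7-methyl-3-methylideneocta-1,6-dien-1-one (not isolated) | CC(C)(C)[Si](c1ccccc1)(c1ccccc1)OC/C(C)=C/CCC(=C)C=C=O | intermediate
9 | racemic 7-[(tert-butyldiphenylsilyloxy)methyl]-7-methyl-2-methylidenebicyclo[3.1.1]heptan-6-one, silyloxymethyl anti and methyl syn to the three-carbon bridge (C5 ketone, C9=CH2) | CC(C)(C)[Si](c1ccccc1)(c1ccccc1)OC[C@@]1(C)[C@@H]2CCC(=C)[C@H]1C2=O | intermediate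
10 | racemic 7-[(tert-butyldiphenylsilyloxy)methyl]-2,7-dimethylbicyclo[3.1.1]hept-2-en-6-one, same relative configuration (C5 ketone, C8=C9) | CC(C)(C)[Si](c1ccccc1)(c1ccccc1)OC[C@@]1(C)[C@@H]2CC=C(C)[C@H]1C2=O | intermediate
11 | triethyl 2-phosphonopropionate | CCOC(=O)C(C)P(=O)(OCC)OCC | starting material
12 | racemic alkylidene ester: C5=C4(CH3)CO2Et, C8=C9(CH3), C11(CH3)CH2OTBDPS; E/Z mixture at C4=C5 | CC(C)(C)[Si](c1ccccc1)(c1ccccc1)OC[C@@]1(C)[C@@H]2CC=C(C)[C@H]1C2=C(C)C(=O)OCC | intermediate
13 | racemic enone ester: as 12 with C7 ketone | CC(C)(C)[Si](c1ccccc1)(c1ccccc1)OC[C@@]1(C)[C@@H]2C(=O)C=C(C)[C@H]1C2=C(C)C(=O)OCC | intermediate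
14 | racemic primary alcohol: as 13 with C1H2OH | OC[C@@]1(C)[C@@H]2C(=O)C=C(C)[C@H]1C2=C(C)C(=O)OCC | intermediate
15 | racemic aldehyde: as 13 with C1HO | O=C[C@@]1(C)[C@@H]2C(=O)C=C(C)[C@H]1C2=C(C)C(=O)OCC | intermediate
16 | allyl 4-methoxybenzyl ether | C=CCOCc1ccc(OC)cc1 | starting material
17 | [(Z)-3-(4-methoxybenzyloxy)allyl]diisopinocampheylborane, isopinocampheyl groups from (−)-α-pinene (not isolated) | COc1ccc(CO/C=C\CB([C@H]2C[C@H]3C[C@H](C3(C)C)[C@@H]2C)[C@H]2C[C@H]3C[C@H](C3(C)C)[C@@H]2C)cc1 | intermediate
18 | (1S,2S)-syn homoallylic alcohol: C1–OH, C2–O-(4-methoxybenzyl), vinyl at C2, on the enone ester core of target configuration | C=C[C@H](OCc1ccc(OC)cc1)[C@@H](O)[C@@]1(C)[C@@H]2C(=O)C=C(C)[C@H]1C2=C(C)C(=O)OCC | intermediate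
19 | triol: vinyl of 18 turned into C3H(OH)–CH2OH (C3 epimers) | OCC(O)[C@H](OCc1ccc(OC)cc1)[C@@H](O)[C@@]1(C)[C@@H]2C(=O)C=C(C)[C@H]1C2=C(C)C(=O)OCC | intermediate
20 | terminal acetonide of 19 (C1–OH free) | CC1(C)OCC(O1)[C@H](OCc2ccc(OC)cc2)[C@@H](O)[C@@]3(C)[C@@H]4C(=O)C=C(C)[C@H]3C4=C(C)C(=O)OCC | intermediate
21 | triol: as 20 with C7–OH and C5=C4(CH3)CH2OH | CC1(C)OCC(O1)[C@H](OCc2ccc(OC)cc2)[C@@H](O)[C@@]3(C)[C@@H]4C(O)C=C(C)[C@H]3C4=C(C)CO | intermediate
22 | N-allylated 2-nitrobenzenesulfonylhydrazine from 21 (not isolated) | CC1(C)OCC(O1)[C@H](OCc2ccc(OC)cc2)[C@@H](O)[C@@]3(C)[C@@H]4C(O)C=C(C)[C@H]3C4=C(C)CN(N)S(=O)(=O)c5ccccc5[N+](=O)[O-] | intermediate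
23 | allylic diazene from 22 (not isolated) | CC1(C)OCC(O1)[C@H](OCc2ccc(OC)cc2)[C@@H](O)[C@@]3(C)[C@@H]4C(O)C=C(C)[C@H]3C4=C(C)CN=N | intermediate
24 | isopropenyl diol: C5–H syn, isopropenyl anti (cis to the C11 side chain), C7–OH, C1–OH | CC1(C)OCC(O1)[C@H](OCc2ccc(OC)cc2)[C@@H](O)[C@@]3(C)[C@@H]4C(O)C=C(C)[C@H]3[C@@H]4C(C)=C | intermediate
25 | isopropenyl enone alcohol: as 24 with C7 ketone | CC1(C)OCC(O1)[C@H](OCc2ccc(OC)cc2)[C@@H](O)[C@@]3(C)[C@@H]4C(=O)C=C(C)[C@H]3[C@@H]4C(C)=C | intermediate
26 | angelic acid, (Z)-2-methylbut-2-enoic acid | C/C=C(/C)C(=O)O | starting material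
27 | angelic 2,4,6-trichlorobenzoic anhydride (not isolated) | C/C=C(/C)C(=O)OC(=O)c1c(Cl)cc(Cl)cc1Cl | intermediate
28 | C1 angelate of 25 | CC1(C)OCC(O1)[C@H](OCc2ccc(OC)cc2)[C@@H](OC(=O)/C(C)=C\C)[C@@]3(C)[C@@H]4C(=O)C=C(C)[C@H]3[C@@H]4C(C)=C | intermediate
29 | C2 alcohol: 28 without the 4-methoxybenzyl group | CC1(C)OCC(O1)[C@H](O)[C@@H](OC(=O)/C(C)=C\C)[C@@]3(C)[C@@H]4C(=O)C=C(C)[C@H]3[C@@H]4C(C)=C | intermediate
30 | isovaleryl chloride | CC(C)CC(=O)Cl | starting material
31 | C2 isovalerate of 29 | CC1(C)OCC(O1)[C@H](OC(=O)CC(C)C)[C@@H](OC(=O)/C(C)=C\C)[C@@]3(C)[C@@H]4C(=O)C=C(C)[C@H]3[C@@H]4C(C)=C | intermediate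
32 | terminal diol from 31 (not isolated) | OCC(O)[C@H](OC(=O)CC(C)C)[C@@H](OC(=O)/C(C)=C\C)[C@@]1(C)[C@@H]2C(=O)C=C(C)[C@H]1[C@@H]2C(C)=C | intermediate
33 | key-step precursor: C3 aldehyde, C2 isovalerate, C1 angelate, on the enone with C5–H and anti isopropenyl | O=C[C@H](OC(=O)CC(C)C)[C@@H](OC(=O)/C(C)=C\C)[C@@]1(C)[C@@H]2C(=O)C=C(C)[C@H]1[C@@H]2C(C)=C | intermediate
34 | CNP0251293.1 | C/C=C(/C)C(=O)O[C@@H]1[C@@H](OC(=O)CC(C)C)[C@@H](O)C(C)(C)[C@@H]2[C@H]3C(=O)C=C(C)[C@@H]2[C@@]13C | target

Total step count: 21. Longest linear sequence: 21 steps (geranyl acetate 1 to target 34); 11, 16, 26 and 30 enter as purchased reagents.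

Steps most likely to fail

Step 21. After hydrogen-atom transfer the C4 radical may open the cyclobutane by β-scission of C5–C6 or C5–C10, which leads to an α-keto or an allylic radical, faster than it closes onto C3. The carbonyl addition may also revert before the alkoxy radical is quenched, or hydrogen may be transferred to the angelate. The fallback changes the bond-forming event from a free-radical carbonyl addition to a polar one by radical–polar crossover. Starting from 33, Co(salen) with PhSiH3 performs the HAT in the presence of CrCl2, so that the C4 radical is intercepted by divalent chromium. The tertiary alkylchromium then adds irreversibly to the C3 aldehyde through a closed, chelated transition state (a Nozaki–Hiyama–Kishi-type addition). The route is rejoined at 34, and no compound outside the list is made (F0).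

Step 15. The Mitsunobu step may engage the secondary hydroxyls at C1 or C7, or the diazene may deliver hydrogen to the face of C5 that is turned toward the C1 side chain. The fallback replaces the diazene by a metal-bound hydride of greater steric demand, in a palladium-catalysed formate hydrogenolysis of Tsuji type. Starting from 21, the primary allylic alcohol is converted selectively (ClCO2Me, pyridine, CH2Cl2, −20 °C) into the allylic methyl carbonate F1. Zerovalent palladium from Pd(OAc)2/PBu3 with HCO2NH4 in THF then ionises it to a π-allyl complex on the open face and passes hydride from the metal to the more substituted terminus C5. This gives 24, where the route is rejoined.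

Step 17. Acylation of the neopentyl C1 hydroxyl, which sits next to the isopropenyl group, may be sluggish, and forcing it may let the Z alkene of the 2-methylbut-2-enoate drift to E. The fallback builds the Z alkene after the acylation. Starting from 25, esterification with 2-[bis(2,2,2-trifluoroethoxy)phosphoryl]propanoic acid (DCC, DMAP, CH2Cl2) gives the phosphonopropionate ester F2. Still–Gennari olefination (KN(SiMe3)2, 18-crown-6, THF, −78 °C, acetaldehyde) then forms the angelate Z-selectively and returns to the route at 28.

Further compounds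

F0 | step 21 | none | none
F1 | step 15 | primary allylic methyl carbonate of 21 | CC1(C)OCC(O1)[C@H](OCc2ccc(OC)cc2)[C@@H](O)[C@@]3(C)[C@@H]4C(O)C=C(C)[C@H]3C4=C(C)COC(=O)OC
F2 | step 17 | C1 2-[bis(2,2,2-trifluoroethoxy)phosphoryl]propanoate of 25 | CC1(C)OCC(O1)[C@H](OCc2ccc(OC)cc2)[C@@H](OC(=O)C(C)P(=O)(OCC(F)(F)F)OCC(F)(F)F)[C@@]3(C)[C@@H]4C(=O)C=C(C)[C@H]3[C@@H]4C(C)=C
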